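Pentaalbaspidin BBBBB is the achiral, symmetric five-ring chain A–CH2–B–CH2–C–CH2–B'–CH2–A' (A, A' = butyrylfilicinic acid; B, C, B' = butyrylphloroglucinol). It has no stereocentre, so no stereochemistry has to be set.
The retrosynthesis first cuts the two outer bonds between CH2 and rings B and B', which releases rings A and A' as an aminomethylated butyrylfilicinic acid. It then cuts the two inner bonds from CH2 to C3 and C5 of ring C.
Enabling feature: C3 and C5 of ring C each lie between two oxygen-bearing ring carbons and are the only C–H positions of the O-methylated ring C monomer. Bromination therefore labels exactly these two atoms, and palladium catalysis can exchange each label for a benzylic carbon.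
Forward, no ring is built. One ketone made from 1,3,5-trimethoxybenzene is divided into the ring C dibromide and the ring B benzylzinc chloride, and one dibromide joins two zinc reagents to give the B–C–B' trimer.
The nine ethers are then cleaved, and rings A and A' (made from phloroglucinol) are attached last at the free carbons of B and B'.

Key step: step 5

Assumption: rings A and A' are drawn as the enol tautomer of the target SMILES. All filicinic acid derivatives equilibrate among their enol forms, which does not affect connectivity.

Step 1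
Reactants: 1 1,3,5-trimethoxybenzene; 2 butyryl chloride
Product: 3 1-(2,4,6-trimethoxyphenyl)butan-1-one
Conditions: SnCl4 (1.1 equiv), CH2Cl2, −10 to 0 °C; ice-cold dilute HCl
Reagents that add atoms: none
Why: Friedel–Crafts acylation: the three C–H sites of 1 are equivalent, the first acyl group shuts down a second acylation, and SnCl4 at low temperature is mild enough that the ortho methyl ethers should stay intact.

Step 2
Reactants: 3 1-(2,4,6-trimethoxyphenyl)butan-1-one
Product: 5 1-(3,5-dibromo-2,4,6-trimethoxyphenyl)butan-1-one (ring C dibromide), via monobromo ketone 4 (not isolated)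
Conditions: NBS (2.1 equiv), MeCN, 0 °C to rt, dark
Reagents that add atoms: N-bromosuccinimide, O=C1CCC(=O)N1Br
Why: Electrophilic aromatic bromination with NBS in a polar solvent: the ring of 3 is still activated by three methoxy groups and offers only C3 and C5, while the absence of acid and light should keep the enolisable CH2 next to the ketone unbrominated.

Step 3
Reactants: 3 1-(2,4,6-trimethoxyphenyl)butan-1-one; 6 formaldehyde (as paraformaldehyde)
Product: 8 1-[3-(chloromethyl)-2,4,6-trimethoxyphenyl]butan-1-one, via benzylic alcohol 7 (not isolated)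
Conditions: (CH2O)n (1.0 equiv), HCl gas (saturation), 1,4-dioxane, 0 to 10 °C
Reagents that add atoms: hydrogen chloride, Cl
Why: Blanc chloromethylation: protonated formaldehyde attacks one of the two equivalent free ring carbons, the excess HCl turns alcohol 7 into the chloride, and limiting formaldehyde, dilution and low temperature should hold back a second chloromethylation and diarylmethane formation (unreacted 3 is recovered).

Step 4
Reactants: 8 1-[3-(chloromethyl)-2,4,6-trimethoxyphenyl]butan-1-one
Product: 9 [(3-butanoyl-2,4,6-trimethoxyphenyl)methyl]zinc chloride (LiCl adduct, THF solution, titrated with iodine and used directly)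
Conditions: Zn dust (2 equiv, TMSCl-activated), LiCl (1.5 equiv), THF, slow addition of 8, 0 °C to rt
Reagents that add atoms: zinc, [Zn]
Why: LiCl-assisted direct insertion of zinc into a benzylic C–Cl bond is a known way to ketone-bearing benzylic zinc chlorides; slow addition of 8 to the metal at 0 °C should limit Wurtz-type dimerisation, and the hindered ketone is not attacked by the soft C–Zn bond.

Step 5
Reactants: 5 1-(3,5-dibromo-2,4,6-trimethoxyphenyl)butan-1-one; 9 [(3-butanoyl-2,4,6-trimethoxyphenyl)methyl]zinc chloride (2.6 equiv)
Product: 11 1-{3,5-bis[(3-butanoyl-2,4,6-trimethoxyphenyl)methyl]-2,4,6-trimethoxyphenyl}butan-1-one (nona-O-methyl B–C–B' trimer), via monocoupled bromide 10 (not isolated)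
Conditions: Pd(OAc)2 (4 mol %), SPhos (8 mol %), THF, 9 added over 2 h at rt, then 55 °C
Reagents that add atoms: none
Why: A little of 9 reduces Pd(OAc)2 to SPhos-ligated zerovalent palladium, which inserts into one C–Br bond of 5; the benzyl group passes from zinc to divalent palladium and reductive elimination forges the aryl–CH2 bond, giving 10, which re-enters the same cycle at its second bromide. This is a Negishi sp2–sp3 coupling of a benzylic zinc chloride with a di-ortho-substituted aryl bromide, a known reaction class for which bulky, electron-rich biaryl phosphines are the usual ligands. No ring is closed and no stereocentre is created; two skeletal C–C bonds form. The step needs site fidelity, and the substrate fixes it: carbon can arrive only where bromine sits (C3 and C5 of ring C), and the free C–H of each ring B stays untouched because no electrophilic benzyl species is present. Oxidative addition is helped by the acyl group and by the twisting of every methoxy group of 5 out of conjugation by its two neighbours; the benzyl ligand has no beta-hydrogen, and the hindered, enolisable ketones are inert to the mild zinc reagent. Slow addition keeps the concentration of 9 low, which should curb homocoupling, and its excess together with gentle heating drives 10 on to 11.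

Step 6
Reactants: 11 nona-O-methyl B–C–B' trimer
Product: 12 1-{3,5-bis[(3-butanoyl-2,4,6-trihydroxyphenyl)methyl]-2,4,6-trihydroxyphenyl}butan-1-one (nonaphenol trimer)
Conditions: BBr3 (18 equiv), CH2Cl2, −78 °C to rt; ice water, 0 °C; handled under argon
Reagents that add atoms: none
Why: Lewis acid ether cleavage: boron binds each ether oxygen (fastest, through chelation, at the six ethers next to a carbonyl), bromide removes the methyl group by SN2 and the cold aqueous quench frees the phenols, and while the oxygens carry boron the rings are poor bases, which should protect the CH2 bridges from protolytic cleavage.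

Step 7
Reactants: 13 phloroglucinol; 2 butyryl chloride
Product: 14 1-(2,4,6-trihydroxyphenyl)butan-1-one (phlorobutyrophenone)
Conditions: AlCl3 (3.5 equiv), CH2Cl2–MeNO2, 0 to 40 °C; ice/HCl
Reagents that add atoms: none
Why: Friedel–Crafts C-acylation of phloroglucinol is a standard entry to acylphloroglucinols, and the chelated acyl group deactivates the ring so that the reaction should stop after one acylation.

Step 8
Reactants: 14 1-(2,4,6-trihydroxyphenyl)butan-1-one
Product: 16 2-butanoyl-3,5-dihydroxy-6,6-dimethylcyclohexa-2,4-dien-1-one (butyrylfilicinic acid), via C-methyl ketone 15 (not isolated)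
Conditions: NaOMe (3.2 equiv), MeI (2.2 equiv), MeOH, 0 °C to rt; dilute HCl
Reagents that add atoms: iodomethane, CI
Why: Dearomatising double C-methylation of the phloroglucinol polyanion: the methylated carbon of 15 is the most electron-rich site and should take the second methyl group, and the product rests as a stabilised triketone enolate, so with limited MeI further methylation is slow and the strongly acidic 16 can be separated by bicarbonate extraction and crystallisation.

Step 9
Reactants: 16 butyrylfilicinic acid; 6 formaldehyde (as formalin)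
Product: 17 2-butanoyl-4-[(dimethylamino)methyl]-3,5-dihydroxy-6,6-dimethylcyclohexa-2,4-dien-1-one (Mannich base, collected as the inner salt)
Conditions: aq Me2NH (1.5 equiv) and formalin (1.2 equiv) premixed in EtOH at 0 °C, then slow addition of 16, 0 °C to rt; filtration
Reagents that add atoms: dimethylamine, CNC
Why: Mannich aminomethylation at C4, the only unsubstituted nucleophilic carbon of the enolised triketone; adding 16 to an excess of the preformed amine–formaldehyde adduct keeps free 16 scarce, which should hold back the methylene-bridged homodimer.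

Step 10
Reactants: 12 nonaphenol trimer; 17 Mannich base of butyrylfilicinic acid (2.4 equiv)
Product: 20 pentaalbaspidin BBBBB, via methylene triketone 18 (not isolated), via tetramer 19 (not isolated)
Conditions: degassed THF–EtOH, 40 °C, 17 added in portions, argon; cold dilute HCl
Reagents that add atoms: none
Why: Elimination–addition (retro-aza-Michael then Michael addition, the known way to join a cyclic triketone to an acylphloroglucinol through one carbon): 17 loses dimethylamine to give acceptor 18, the only free carbon of ring B and then of ring B' adds to its CH2 terminus and rearomatises, and because the bridging carbon is already bound to ring A the trimer can act only as the nucleophile, which excludes trimer–trimer bridging.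

Compound list
1 | 1,3,5-trimethoxybenzene | COc1cc(OC)cc(OC)c1 | starting material
2 | butyryl chloride | CCCC(Cl)=O | starting material
3 | 1-(2,4,6-trimethoxyphenyl)butan-1-one | CCCC(=O)c1c(OC)cc(OC)cc1OC | intermediate
4 | 1-(3-bromo-2,4,6-trimethoxyphenyl)butan-1-one (not isolated) | CCCC(=O)c1c(OC)cc(OC)c(Br)c1OC | intermediate
5 | 1-(3,5-dibromo-2,4,6-trimethoxyphenyl)butan-1-one | CCCC(=O)c1c(OC)c(Br)c(OC)c(Br)c1OC | intermediate
6 | formaldehyde (paraformaldehyde or formalin) | C=O | starting material
7 | 1-[3-(hydroxymethyl)-2,4,6-trimethoxyphenyl]butan-1-one (not isolated) | CCCC(=O)c1c(OC)cc(OC)c(CO)c1OC | intermediate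
8 | 1-[3-(chloromethyl)-2,4,6-trimethoxyphenyl]butan-1-one | CCCC(=O)c1c(OC)cc(OC)c(CCl)c1OC | intermediate
9 | [(3-butanoyl-2,4,6-trimethoxyphenyl)methyl]zinc chloride | CCCC(=O)c1c(OC)cc(OC)c(C[Zn]Cl)c1OC | intermediate
10 | 1-{3-bromo-5-[(3-butanoyl-2,4,6-trimethoxyphenyl)methyl]-2,4,6-trimethoxyphenyl}butan-1-one (not isolated) | CCCC(=O)c1c(OC)c(Br)c(OC)c(Cc2c(OC)cc(OC)c(C(=O)CCC)c2OC)c1OC | intermediate
11 | 1-{3,5-bis[(3-butanoyl-2,4,6-trimethoxyphenyl)methyl]-2,4,6-trimethoxyphenyl}butan-1-one | CCCC(=O)c1c(OC)c(Cc2c(OC)cc(OC)c(C(=O)CCC)c2OC)c(OC)c(Cc2c(OC)cc(OC)c(C(=O)CCC)c2OC)c1OC | intermediate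
12 | 1-{3,5-bis[(3-butanoyl-2,4,6-trihydroxyphenyl)methyl]-2,4,6-trihydroxyphenyl}butan-1-one | CCCC(=O)c1c(O)c(Cc2c(O)cc(O)c(C(=O)CCC)c2O)c(O)c(Cc2c(O)cc(O)c(C(=O)CCC)c2O)c1O | intermediate
13 | phloroglucinol | Oc1cc(O)cc(O)c1 | starting material
14 | 1-(2,4,6-trihydroxyphenyl)butan-1-one | CCCC(=O)c1c(O)cc(O)cc1O | intermediate
15 | 1-(2,4,6-trihydroxy-3-methylphenyl)butan-1-one (not isolated) | CCCC(=O)c1c(O)cc(O)c(C)c1O | intermediate
16 | 2-butanoyl-3,5-dihydroxy-6,6-dimethylcyclohexa-2,4-dien-1-one (butyrylfilicinic acid) | CCCC(=O)C1=C(O)C=C(O)C(C)(C)C1=O | intermediate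
17 | 2-butanoyl-4-[(dimethylamino)methyl]-3,5-dihydroxy-6,6-dimethylcyclohexa-2,4-dien-1-one | CCCC(=O)C1=C(O)C(CN(C)C)=C(O)C(C)(C)C1=O | intermediate
18 | 2-butanoyl-3-hydroxy-6,6-dimethyl-4-methylidenecyclohex-2-ene-1,5-dione (not isolated) | CCCC(=O)C1=C(O)C(=C)C(=O)C(C)(C)C1=O | intermediate
19 | A–B–C–B' tetramer: trimer 12 bearing one (butyrylfilicinic acid-4-yl)methyl group on ring B, ring B' still free (not isolated) | CCCC(=O)C1=C(O)C(Cc2c(O)c(Cc3c(O)c(Cc4c(O)cc(O)c(C(=O)CCC)c4O)c(O)c(C(=O)CCC)c3O)c(O)c(C(=O)CCC)c2O)=C(O)C(C)(C)C1=O | intermediate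
20 | pentaalbaspidin BBBBB | CCCC(=O)C1=C(O)C(Cc2c(O)c(Cc3c(O)c(Cc4c(O)c(CC5=C(O)C(C)(C)C(=O)C(C(=O)CCC)=C5O)c(O)c(C(=O)CCC)c4O)c(O)c(C(=O)CCC)c3O)c(O)c(C(=O)CCC)c2O)=C(O)C(C)(C)C1=O | target

Total step count: 10.
Longest linear sequence: 6 steps (1, 3, 4, 5, 6, 10) from 1,3,5-trimethoxybenzene. The ring C branch (steps 1, 2) and the ring A branch (steps 7, 8, 9) converge on it.

Steps most likely to fail

**Step 5.** Oxidative addition at a C–Br bond between two methoxy groups may be slow. That leaves room for protodebromination, for stalling after the first coupling and for homocoupling of the zinc reagent. The fallback sets out from 8 and 3 and returns at 11, and it replaces cross-coupling by a blocked Friedel–Crafts benzylation.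
- The free ring carbon of 8 is brominated (NBS, MeCN) to give 1-[3-bromo-5-(chloromethyl)-2,4,6-trimethoxyphenyl]butan-1-one F1.
- Two equivalents of F1 benzylate both free carbons of 3 (FeCl3 cat., CH2Cl2, 0 °C). This gives 1-{3,5-bis[(3-bromo-5-butanoyl-2,4,6-trimethoxyphenyl)methyl]-2,4,6-trimethoxyphenyl}butan-1-one F2. The bromine atoms keep the terminal rings from acting as nucleophiles, and the methyl ethers rule out quinone methide exchange.
- Hydrogenolysis of the two C–Br bonds (H2, Pd/C, Et3N, EtOAc–MeOH) then gives 11.

**Step 6.** Ether cleavage may stop short at the three methoxy groups para to the acyl groups. Forcing it may bring protolytic rupture and exchange of the CH2 bridges once the rings are freed in the presence of HBr. The fallback sets out from 14 and returns at 12, and it changes the protecting group so that the last deprotection is neutral.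
- 14 is O-benzylated (BnBr, K2CO3, DMF, 60 °C) to 1-[2,4,6-tris(benzyloxy)phenyl]butan-1-one F3, which goes through the same operations as 3.
- NBS gives 1-[2,4,6-tris(benzyloxy)-3,5-dibromophenyl]butan-1-one F4.
- 6 and HCl give 1-[2,4,6-tris(benzyloxy)-3-(chloromethyl)phenyl]butan-1-one F5.
- Zn and LiCl give {[2,4,6-tris(benzyloxy)-3-butanoylphenyl]methyl}zinc chloride F6.
- Pd(OAc)2/SPhos joins F4 with two F6 to the nona-O-benzyl B–C–B' trimer F7.
- Hydrogenolysis (H2, Pd/C, EtOAc–MeOH, rt) frees all nine phenols and gives 12.

**Step 10.** Three processes may erode the double bridging: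
- Retro-Mannich loss of the bridging carbon can free filicinic acid, which then captures the methylene triketone.
- The second bridging may remain incomplete.
- Amine or heat may drive exchange of the CH2 bridges.

The fallback sets out from 12 and 16 and returns at 20, and it reverses the roles of the partners.
- 12 is aminomethylated at both free terminal carbons (6, Me2NH, EtOH, 0 °C to rt). This gives 1-{3,5-bis({3-butanoyl-5-[(dimethylamino)methyl]-2,4,6-trihydroxyphenyl}methyl)-2,4,6-trihydroxyphenyl}butan-1-one F8, which has no free nucleophilic carbon left.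
- Warming F8 with a large excess of 16 (dioxane, 60 °C) replaces each dimethylamino group by C4 of a filicinic acid ring through elimination–addition and gives 20. The excess of 16 is recovered.

Further compounds
F1 | step 5 | 1-[3-bromo-5-(chloromethyl)-2,4,6-trimethoxyphenyl]butan-1-one | CCCC(=O)c1c(OC)c(Br)c(OC)c(CCl)c1OC
F2 | step 5 | 1-{3,5-bis[(3-bromo-5-butanoyl-2,4,6-trimethoxyphenyl)methyl]-2,4,6-trimethoxyphenyl}butan-1-one | CCCC(=O)c1c(OC)c(Cc2c(OC)c(Br)c(OC)c(C(=O)CCC)c2OC)c(OC)c(Cc2c(OC)c(Br)c(OC)c(C(=O)CCC)c2OC)c1OC
F3 | step 6 | 1-[2,4,6-tris(benzyloxy)phenyl]butan-1-one | CCCC(=O)c1c(OCc2ccccc2)cc(OCc2ccccc2)cc1OCc1ccccc1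
F4 | step 6 | 1-[2,4,6-tris(benzyloxy)-3,5-dibromophenyl]butan-1-one | CCCC(=O)c1c(OCc2ccccc2)c(Br)c(OCc2ccccc2)c(Br)c1OCc1ccccc1
F5 | step 6 | 1-[2,4,6-tris(benzyloxy)-3-(chloromethyl)phenyl]butan-1-one | CCCC(=O)c1c(OCc2ccccc2)cc(OCc2ccccc2)c(CCl)c1OCc1ccccc1
F6 | step 6 | {[2,4,6-tris(benzyloxy)-3-butanoylphenyl]methyl}zinc chloride | CCCC(=O)c1c(OCc2ccccc2)cc(OCc2ccccc2)c(C[Zn]Cl)c1OCc1ccccc1
F7 | step 6 | nona-O-benzyl B–C–B' trimer | CCCC(=O)c1c(OCc2ccccc2)c(Cc3c(OCc4ccccc4)cc(OCc4ccccc4)c(C(=O)CCC)c3OCc3ccccc3)c(OCc2ccccc2)c(Cc3c(OCc4ccccc4)cc(OCc4ccccc4)c(C(=O)CCC)c3OCc3ccccc3)c1OCc1ccccc1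
F8 | step 10 | 1-{3,5-bis({3-butanoyl-5-[(dimethylamino)methyl]-2,4,6-trihydroxyphenyl}methyl)-2,4,6-trihydroxyphenyl}butan-1-one | CCCC(=O)c1c(O)c(Cc2c(O)c(CN(C)C)c(O)c(C(=O)CCC)c2O)c(O)c(Cc2c(O)c(CN(C)C)c(O)c(C(=O)CCC)c2O)c1O
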